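**Strategy.** Ring C of the lower (epicatechin) unit is disconnected at C4–C4a and O1–C8a, so the C2–O1 bond is never broken and a syn glycolate aldol adduct maps directly onto the 2,3-cis flavan. The key step exploits ring A of that unit: C8a is meta to the oxygens on C5 and C7, C4a is ortho to the C5 oxygen, so the 3,5-dioxygenated benzyne (C4a≡C8a) takes up an alkoxide at C8a and the carbanion formed at C4a closes ring C on a primary bromide. Its precursors are an acyclic bromo alcohol and a silylaryl triflate. The upper unit, from the same glycolate imide, is then joined at C4 by Friedel–Crafts coupling and all benzyl ethers are removed.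

Key step: step 8

Assumption (chemistry): the NaBH4 reduction in step 12 is expected to give both epimers at the new carbinol carbon, so 29, 30 and 31 are written without a descriptor there; that carbon becomes planar in step 14. Compounds 1, 2, 5, 10, 22 and 26 are taken as commercial.

**Step 1**
Reactants: 1 (S)-4-benzyloxazolidin-2-one; 2 (benzyloxy)acetyl chloride
Product: 4 (S)-4-benzyl-3-[(benzyloxy)acetyl]oxazolidin-2-one, via N-lithio oxazolidinone 3 (not isolated)
Conditions: n-BuLi, THF, −78 °C; then 2, −78 → 0 °C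
Reagents that add atoms: none
Why: N-acylation of the lithiated oxazolidinone by the acid chloride is the standard entry to the imide and touches no stereocentre.

**Step 2**
Reactants: 4 (S)-4-benzyl-3-[(benzyloxy)acetyl]oxazolidin-2-one; 5 3,4-bis(benzyloxy)benzaldehyde
Product: 7 (S)-4-benzyl-3-[(2S,3R)-2-(benzyloxy)-3-[3,4-bis(benzyloxy)phenyl]-3-hydroxypropanoyl]oxazolidin-2-one, via boron enolate 6 (not isolated)
Conditions: Bu2BOTf, Et3N, CH2Cl2, −78 → 0 °C; then 5, −78 → 0 °C; H2O2, MeOH, pH 7 buffer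
Reagents that add atoms: none
Why: Evans syn aldol reaction: the (Z)-boron enolate should react through a closed chair transition state on the face opposite the auxiliary benzyl group, setting C2 (S) and C3 (R) of the acyl chain, the future C3 and C2 of the lower unit.

**Step 3**
Reactants: 7 (S)-4-benzyl-3-[(2S,3R)-2-(benzyloxy)-3-[3,4-bis(benzyloxy)phenyl]-3-hydroxypropanoyl]oxazolidin-2-one
Product: 8 (1R,2R)-2-(benzyloxy)-1-[3,4-bis(benzyloxy)phenyl]propane-1,3-diol
Conditions: LiBH4, MeOH (1 equiv), THF, 0 °C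
Reagents that add atoms: none
Why: Reductive cleavage of the imide by LiBH4 should release the primary alcohol and the auxiliary without touching the two carbinol centres.

**Step 4**
Reactants: 8 (1R,2R)-2-(benzyloxy)-1-[3,4-bis(benzyloxy)phenyl]propane-1,3-diol
Product: 9 (1R,2S)-2-(benzyloxy)-1-[3,4-bis(benzyloxy)phenyl]-3-bromopropan-1-ol
Conditions: CBr4, PPh3, CH2Cl2, 0 °C
Reagents that add atoms: carbon tetrabromide, BrC(Br)(Br)Br
Why: Appel reaction: the unhindered primary hydroxyl should form the alkoxyphosphonium ion much faster than the flanked benzylic one, so only the terminal carbon is brominated (the descriptor at C2 changes by priority only).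

**Step 5**
Reactants: 10 3,5-bis(benzyloxy)phenol
Product: 11 3,5-bis(benzyloxy)phenyl N-isopropylcarbamate
Conditions: i-PrNCO, Et3N (cat.), CH2Cl2, rt
Reagents that add atoms: isopropyl isocyanate, CC(C)N=C=O
Why: Carbamoylation of the phenol by an isocyanate installs the directing group for the ortho-metalation that follows.

**Step 6**
Reactants: 11 3,5-bis(benzyloxy)phenyl N-isopropylcarbamate
Product: 15 3,5-bis(benzyloxy)-2-(trimethylsilyl)phenyl N-isopropylcarbamate, via N-silyl carbamate 12 (not isolated), via aryllithium 13 (not isolated), via N-silyl C-silyl carbamate 14 (not isolated)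
Conditions: TBSOTf, TMEDA, Et2O, 0 °C → rt; n-BuLi, TMEDA, −78 °C; TMSCl, −78 °C → rt; aq. NaHSO4
Reagents that add atoms: chlorotrimethylsilane, C[Si](C)(C)Cl
Why: Directed ortho-metalation: after N-silylation in the flask the carbamate should direct lithiation to the carbon between itself and a benzyloxy group, TMSCl quenches the aryllithium, and the N-silyl group is lost on acidic work-up.

**Step 7**
Reactants: 15 3,5-bis(benzyloxy)-2-(trimethylsilyl)phenyl N-isopropylcarbamate
Product: 17 3,5-bis(benzyloxy)-2-(trimethylsilyl)phenyl trifluoromethanesulfonate, via silyl phenol 16 (not isolated)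
Conditions: DBU, Et2NH, MeCN, 40 °C; then PhNTf2, rt
Reagents that add atoms: N-phenylbis(trifluoromethanesulfonimide), O=S(=O)(N(c1ccccc1)S(=O)(=O)C(F)(F)F)C(F)(F)F
Why: Base-induced (E1cB) cleavage of the secondary carbamate, with the isocyanate scavenged by Et2NH, should give the phenoxide, which is triflated in the same flask.

**Step 8**
Reactants: 9 (1R,2S)-2-(benzyloxy)-1-[3,4-bis(benzyloxy)phenyl]-3-bromopropan-1-ol; 17 3,5-bis(benzyloxy)-2-(trimethylsilyl)phenyl trifluoromethanesulfonate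
Product: 21 (2R,3R)-3,5,7-tris(benzyloxy)-2-[3,4-bis(benzyloxy)phenyl]chromane, via sodium alkoxide 18 (not isolated), via 3,5-bis(benzyloxy)benzyne 19 (not isolated), via aryl anion 20 (not isolated)
Conditions: 9, NaH, THF, −20 °C; then added slowly to 17 (1.5 equiv), CsF, 18-crown-6, THF, 0 °C → rt
Reagents that add atoms: none
Why: Proposed new method: fluoride-induced 1,2-elimination of 17 releases aryne 19, alkoxide 18 adds to the aryne carbon that becomes C8a, and the aryl anion 20 so formed at C4a displaces the primary bromide in a Parham-type alkylation, so that O1–C8a and C4–C4a form in one operation. The closest known reaction types are aryne annulations in which an oxygen nucleophile adds and the aryl anion is trapped by a tethered carbonyl group, O-arylation of alkoxides by arynes, and Parham cyclisation of aryllithiums onto alkyl bromides; trapping by a tethered C(sp3)–Br is the new element. Ring C closes in the 6-exo-tet mode. No stereocentre is formed, and C2 and C3 keep the aldol configuration because neither C–O bond is broken and no enolisable position remains. The step needs regioselective addition at C8a, which the C5 benzyloxy group flanking the aryne should secure by polarising the triple bond and stabilising the carbanion at C4a inductively. It also needs cyclisation to outrun protonation of 20 and aryne capture to outrun oxetane formation from 18, which the aprotic medium, the absence of any O–H group and the slow addition of 18 to an excess of the aryne source are meant to secure.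

**Step 9**
Reactants: 4 (S)-4-benzyl-3-[(benzyloxy)acetyl]oxazolidin-2-one; 22 4-(benzyloxy)benzaldehyde
Product: 24 (S)-4-benzyl-3-[(2S,3R)-2-(benzyloxy)-3-[4-(benzyloxy)phenyl]-3-hydroxypropanoyl]oxazolidin-2-one, via titanium enolate 23 (not isolated)
Conditions: TiCl4, i-Pr2NEt, N-methyl-2-pyrrolidinone, CH2Cl2, −78 °C; then 22, −78 → −40 °C; aq. NH4Cl
Reagents that add atoms: none
Why: Titanium-mediated Evans syn aldol reaction after soft enolisation: with N-methyl-2-pyrrolidinone on titanium, the (Z)-trichlorotitanium enolate should react through the non-chelated chair transition state on the face opposite the auxiliary benzyl group, setting C2 (S) and C3 (R) of the acyl chain, the future C3 and C2 of the upper unit, without an oxidative work-up.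

**Step 10**
Reactants: 24 (S)-4-benzyl-3-[(2S,3R)-2-(benzyloxy)-3-[4-(benzyloxy)phenyl]-3-hydroxypropanoyl]oxazolidin-2-one
Product: 25 (2S,3R)-2-(benzyloxy)-3-[4-(benzyloxy)phenyl]-3-hydroxy-N-methoxy-N-methylpropanamide
Conditions: AlMe3, MeNH(OMe)·HCl, CH2Cl2, 0 °C → rt; aq. potassium sodium tartrate (KNaC4H4O6) work-up
Reagents that add atoms: N,O-dimethylhydroxylamine hydrochloride, CNOC.Cl
Why: Transamidation of the imide by the aluminium amide (Weinreb amide formation), assisted by the free β-hydroxyl, should remove the auxiliary without epimerisation.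

**Step 11**
Reactants: 25 (2S,3R)-2-(benzyloxy)-3-[4-(benzyloxy)phenyl]-3-hydroxy-N-methoxy-N-methylpropanamide; 26 4-(benzyloxy)-1-bromo-2-fluorobenzene
Product: 28 (2S,3R)-2-(benzyloxy)-1-[4-(benzyloxy)-2-fluorophenyl]-3-[4-(benzyloxy)phenyl]-3-hydroxypropan-1-one, via aryllithium 27 (not isolated)
Conditions: 26 (2.5 equiv), n-BuLi, THF, −78 °C; then 25, −78 °C; aq. NH4Cl
Reagents that add atoms: none
Why: Bromine–lithium exchange followed by Weinreb ketone synthesis: one equivalent of 27 deprotonates the hydroxyl, a second adds to give a chelate that collapses to the ketone only on work-up, and at −78 °C the ortho-fluoro aryllithium should not lose LiF.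

**Step 12**
Reactants: 28 (2S,3R)-2-(benzyloxy)-1-[4-(benzyloxy)-2-fluorophenyl]-3-[4-(benzyloxy)phenyl]-3-hydroxypropan-1-one
Product: 29 (2S,3R)-2-(benzyloxy)-1-[4-(benzyloxy)-2-fluorophenyl]-3-[4-(benzyloxy)phenyl]propane-1,3-diol (both C1 epimers)
Conditions: NaBH4, MeOH/THF, 0 °C
Reagents that add atoms: none
Why: Carbonyl reduction removes the only enolisable position before the basic ring closure, and the configuration of the new carbinol is irrelevant because that carbon is ionised in step 14.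

**Step 13**
Reactants: 29 (2S,3R)-2-(benzyloxy)-1-[4-(benzyloxy)-2-fluorophenyl]-3-[4-(benzyloxy)phenyl]propane-1,3-diol
Product: 31 (2R,3R)-3,7-bis(benzyloxy)-2-[4-(benzyloxy)phenyl]chroman-4-ol (both C4 epimers), via dipotassium dialkoxide 30 (not isolated)
Conditions: KOtBu (3 equiv), DMSO/THF, 60 °C
Reagents that add atoms: none
Why: Intramolecular nucleophilic aromatic substitution (SNAr, 6-exo) of fluoride by the alkoxide on the future C2 should form O1–C8a of the upper unit with retention at that carbon; the fluorine is meta to the benzyloxy group and the other alkoxide could only close a four-membered ring.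

**Step 14**
Reactants: 31 (2R,3R)-3,7-bis(benzyloxy)-2-[4-(benzyloxy)phenyl]chroman-4-ol; 21 (2R,3R)-3,5,7-tris(benzyloxy)-2-[3,4-bis(benzyloxy)phenyl]chromane
Product: 33 (2R,3R)-3,5,7-tris(benzyloxy)-2-[3,4-bis(benzyloxy)phenyl]-8-{(2R,3R,4R)-3,7-bis(benzyloxy)-2-[4-(benzyloxy)phenyl]chroman-4-yl}chromane, via C4 benzylic cation 32 (not isolated)
Conditions: 21 (4 equiv), TMSOTf (1 equiv), CH2Cl2, −78 °C; aq. NaHCO3
Reagents that add atoms: none
Why: Friedel–Crafts-type interflavan coupling: ionisation of the C4 carbinol gives a cation stabilised by O1 and the C7 oxygen, and C8 of 21, the more nucleophilic and less hindered free position of its ring A, should attack anti to the C3 benzyloxy group of the 2,3-cis cation, setting C4 as R (3,4-trans).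

**Step 15**
Reactants: 33 (2R,3R)-3,5,7-tris(benzyloxy)-2-[3,4-bis(benzyloxy)phenyl]-8-{(2R,3R,4R)-3,7-bis(benzyloxy)-2-[4-(benzyloxy)phenyl]chroman-4-yl}chromane
Product: 34 (2R,3R)-2-(3,4-dihydroxyphenyl)-8-[(2R,3R,4R)-3,7-dihydroxy-2-(4-hydroxyphenyl)chroman-4-yl]chromane-3,5,7-triol
Conditions: H2 (1 atm), Pd(OH)2/C, THF/MeOH/H2O, rt
Reagents that add atoms: none
Why: Hydrogenolysis of the eight benzyl ethers over Pd(OH)2 on carbon should free all hydroxyl groups while the cyclic C2–O1 ethers and the interflavan bond stay intact.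

**Compound list**

1 | (S)-4-benzyloxazolidin-2-one | O=C1N[C@@H](Cc2ccccc2)CO1 | starting material
2 | (benzyloxy)acetyl chloride | O=C(Cl)COCc1ccccc1 | starting material
3 | N-lithio derivative of 1 | [Li]N1C(=O)OC[C@@H]1Cc1ccccc1 | intermediate (not isolated)
4 | (S)-4-benzyl-3-[(benzyloxy)acetyl]oxazolidin-2-one | O=C(COCc1ccccc1)N1C(=O)OC[C@@H]1Cc1ccccc1 | intermediate
5 | 3,4-bis(benzyloxy)benzaldehyde | O=Cc1ccc(OCc2ccccc2)c(OCc2ccccc2)c1 | starting material
6 | (Z)-dibutylboron enolate of 4 | CCCCB(CCCC)O/C(=C\OCc1ccccc1)N1C(=O)OC[C@@H]1Cc1ccccc1 | intermediate (not isolated)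
7 | (S)-4-benzyl-3-[(2S,3R)-2-(benzyloxy)-3-[3,4-bis(benzyloxy)phenyl]-3-hydroxypropanoyl]oxazolidin-2-one | O=C([C@@H](OCc1ccccc1)[C@H](O)c1ccc(OCc2ccccc2)c(OCc2ccccc2)c1)N1C(=O)OC[C@@H]1Cc1ccccc1 | intermediate
8 | (1R,2R)-2-(benzyloxy)-1-[3,4-bis(benzyloxy)phenyl]propane-1,3-diol | OC[C@@H](OCc1ccccc1)[C@H](O)c1ccc(OCc2ccccc2)c(OCc2ccccc2)c1 | intermediate
9 | (1R,2S)-2-(benzyloxy)-1-[3,4-bis(benzyloxy)phenyl]-3-bromopropan-1-ol | BrC[C@@H](OCc1ccccc1)[C@H](O)c1ccc(OCc2ccccc2)c(OCc2ccccc2)c1 | intermediate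
10 | 3,5-bis(benzyloxy)phenol | Oc1cc(OCc2ccccc2)cc(OCc2ccccc2)c1 | starting material
11 | 3,5-bis(benzyloxy)phenyl N-isopropylcarbamate | CC(C)NC(=O)Oc1cc(OCc2ccccc2)cc(OCc2ccccc2)c1 | intermediate
12 | 3,5-bis(benzyloxy)phenyl N-(tert-butyldimethylsilyl)-N-isopropylcarbamate | CC(C)N(C(=O)Oc1cc(OCc2ccccc2)cc(OCc2ccccc2)c1)[Si](C)(C)C(C)(C)C | intermediate (not isolated)
13 | 2-lithio derivative of 12 | CC(C)N(C(=O)Oc1cc(OCc2ccccc2)cc(OCc2ccccc2)c1[Li])[Si](C)(C)C(C)(C)C | intermediate (not isolated)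
14 | 3,5-bis(benzyloxy)-2-(trimethylsilyl)phenyl N-(tert-butyldimethylsilyl)-N-isopropylcarbamate | CC(C)N(C(=O)Oc1cc(OCc2ccccc2)cc(OCc2ccccc2)c1[Si](C)(C)C)[Si](C)(C)C(C)(C)C | intermediate (not isolated)
15 | 3,5-bis(benzyloxy)-2-(trimethylsilyl)phenyl N-isopropylcarbamate | CC(C)NC(=O)Oc1cc(OCc2ccccc2)cc(OCc2ccccc2)c1[Si](C)(C)C | intermediate
16 | 3,5-bis(benzyloxy)-2-(trimethylsilyl)phenol | Oc1cc(OCc2ccccc2)cc(OCc2ccccc2)c1[Si](C)(C)C | intermediate (not isolated)
17 | 3,5-bis(benzyloxy)-2-(trimethylsilyl)phenyl trifluoromethanesulfonate | C[Si](C)(C)c1c(OS(=O)(=O)C(F)(F)F)cc(OCc2ccccc2)cc1OCc1ccccc1 | intermediate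
18 | sodium alkoxide of 9 | BrC[C@@H](OCc1ccccc1)[C@H]([O-])c1ccc(OCc2ccccc2)c(OCc2ccccc2)c1.[Na+] | intermediate (not isolated)
19 | 3,5-bis(benzyloxy)benzyne | O(Cc1ccccc1)C1=CC(OCc2ccccc2)=CC#C1 | intermediate (not isolated)
20 | sodium 2-{(1R,2S)-2-(benzyloxy)-1-[3,4-bis(benzyloxy)phenyl]-3-bromopropoxy}-4,6-bis(benzyloxy)benzenide | BrC[C@@H](OCc1ccccc1)[C@H](Oc1cc(OCc2ccccc2)cc(OCc2ccccc2)[c-]1)c1ccc(OCc2ccccc2)c(OCc2ccccc2)c1.[Na+] | intermediate (not isolated)
21 | (2R,3R)-3,5,7-tris(benzyloxy)-2-[3,4-bis(benzyloxy)phenyl]chromane (penta-O-benzyl epicatechin) | c1c(OCc3ccccc3)cc(OCc3ccccc3)c2c1O[C@H](c1ccc(OCc3ccccc3)c(OCc3ccccc3)c1)[C@H](OCc1ccccc1)C2 | intermediate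
22 | 4-(benzyloxy)benzaldehyde | O=Cc1ccc(OCc2ccccc2)cc1 | starting material
23 | (Z)-trichlorotitanium enolate of 4 | Cl[Ti](Cl)(Cl)O/C(=C\OCc1ccccc1)N1C(=O)OC[C@@H]1Cc1ccccc1 | intermediate (not isolated)
24 | (S)-4-benzyl-3-[(2S,3R)-2-(benzyloxy)-3-[4-(benzyloxy)phenyl]-3-hydroxypropanoyl]oxazolidin-2-one | O=C([C@@H](OCc1ccccc1)[C@H](O)c1ccc(OCc2ccccc2)cc1)N1C(=O)OC[C@@H]1Cc1ccccc1 | intermediate
25 | (2S,3R)-2-(benzyloxy)-3-[4-(benzyloxy)phenyl]-3-hydroxy-N-methoxy-N-methylpropanamide | CON(C)C(=O)[C@@H](OCc1ccccc1)[C@H](O)c1ccc(OCc2ccccc2)cc1 | intermediate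
26 | 4-(benzyloxy)-1-bromo-2-fluorobenzene | Fc1cc(OCc2ccccc2)ccc1Br | starting material
27 | [4-(benzyloxy)-2-fluorophenyl]lithium | [Li]c1ccc(OCc2ccccc2)cc1F | intermediate (not isolated)
28 | (2S,3R)-2-(benzyloxy)-1-[4-(benzyloxy)-2-fluorophenyl]-3-[4-(benzyloxy)phenyl]-3-hydroxypropan-1-one | O=C(c1ccc(OCc2ccccc2)cc1F)[C@@H](OCc1ccccc1)[C@H](O)c1ccc(OCc2ccccc2)cc1 | intermediate
29 | (2S,3R)-2-(benzyloxy)-1-[4-(benzyloxy)-2-fluorophenyl]-3-[4-(benzyloxy)phenyl]propane-1,3-diol (both C1 epimers) | OC(c1ccc(OCc2ccccc2)cc1F)[C@@H](OCc1ccccc1)[C@H](O)c1ccc(OCc2ccccc2)cc1 | intermediate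
30 | dipotassium dialkoxide of 29 | [O-]C(c1ccc(OCc2ccccc2)cc1F)[C@@H](OCc1ccccc1)[C@H]([O-])c1ccc(OCc2ccccc2)cc1.[K+].[K+] | intermediate (not isolated)
31 | (2R,3R)-3,7-bis(benzyloxy)-2-[4-(benzyloxy)phenyl]chroman-4-ol (both C4 epimers) | c1ccccc1COc1ccc([C@H]2Oc3cc(OCc4ccccc4)ccc3C(O)[C@H]2OCc2ccccc2)cc1 | intermediate
32 | (2R,3R)-3,7-bis(benzyloxy)-2-[4-(benzyloxy)phenyl]chroman-4-ylium trifluoromethanesulfonate | c1ccccc1COc1ccc([C@H]2Oc3cc(OCc4ccccc4)ccc3[CH+][C@H]2OCc2ccccc2)cc1.[O-]S(=O)(=O)C(F)(F)F | intermediate (not isolated)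
33 | (2R,3R)-3,5,7-tris(benzyloxy)-2-[3,4-bis(benzyloxy)phenyl]-8-{(2R,3R,4R)-3,7-bis(benzyloxy)-2-[4-(benzyloxy)phenyl]chroman-4-yl}chromane | c1ccccc1COc1ccc([C@H]2Oc3cc(OCc5ccccc5)ccc3[C@H](c3c(OCc5ccccc5)cc(OCc5ccccc5)c4c3O[C@H](c3ccc(OCc5ccccc5)c(OCc5ccccc5)c3)[C@H](OCc3ccccc3)C4)[C@H]2OCc2ccccc2)cc1 | intermediate
34 | (2R,3R)-2-(3,4-dihydroxyphenyl)-8-[(2R,3R,4R)-3,7-dihydroxy-2-(4-hydroxyphenyl)chroman-4-yl]chromane-3,5,7-triol | Oc1ccc([C@H]2Oc3cc(O)ccc3[C@H](c3c(O)cc(O)c4c3O[C@H](c3ccc(O)c(O)c3)[C@H](O)C4)[C@H]2O)cc1 | target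

**Step count and risks**

Total step count: 15. Longest linear sequence: 8 steps (steps 1, 9, 10, 11, 12, 13, 14, 15).

Steps most likely to fail:

1. Step 8 (the proposed new method). The aryl anion may be protonated before it alkylates, the alkoxide may close to an oxetane before it meets the aryne, or the addition may lose its regiocontrol. The fallback sets out from diol 8 and comes back at 21, forming the two bonds one after the other by known reactions. Silylation of the primary hydroxyl (TBSCl, imidazole, DMF) should give (1R,2R)-2-(benzyloxy)-1-[3,4-bis(benzyloxy)phenyl]-3-[(tert-butyldimethylsilyl)oxy]propan-1-ol F1. Palladium-catalysed C–O cross-coupling of its benzylic hydroxyl with commercial 1-bromo-3,5-bis(benzyloxy)benzene ([Pd(C3H5)Cl]2, RockPhos, Cs2CO3, toluene, 90 °C) forms O1–C8a with retention at C2 and should give the aryl ether {[(2R,3R)-2-(benzyloxy)-3-[3,4-bis(benzyloxy)phenyl]-3-[3,5-bis(benzyloxy)phenoxy]propyl]oxy}(tert-butyl)dimethylsilane F2. TBAF in THF should give (2R,3R)-2-(benzyloxy)-3-[3,4-bis(benzyloxy)phenyl]-3-[3,5-bis(benzyloxy)phenoxy]propan-1-ol F3, and Dess–Martin periodinane the aldehyde (2S,3R)-2-(benzyloxy)-3-[3,4-bis(benzyloxy)phenyl]-3-[3,5-bis(benzyloxy)phenoxy]propanal F4. BF3·OEt2 in CH2Cl2 at −78 °C should then close ring C by intramolecular Friedel–Crafts hydroxyalkylation at either of the two equivalent ortho positions of the phloroglucinol ring, giving (2R,3R)-3,5,7-tris(benzyloxy)-2-[3,4-bis(benzyloxy)phenyl]chroman-4-ol F5, which Et3SiH reduces in the same flask to 21.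

2. Step 14. The cation may be attacked through C6 of 21 instead of C8, the electrophile may condense with its own ring A, and the acid may re-ionise the new interflavan bond. The fallback sets out from 31 and comes back at 33, replacing acid ionisation of a carbinol by thiophilic activation under neutral conditions. Benzyl mercaptan with BF3·OEt2 in CH2Cl2 at −78 °C should convert 31 into the bench-stable thioether (2R,3S,4S)-3,7-bis(benzyloxy)-2-[4-(benzyloxy)phenyl]-4-(benzylsulfanyl)chromane F6. AgBF4 in THF at 0 °C in the presence of excess 21 should then release the same cation without a protic or Lewis acid and give 33.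

3. Step 13. The unactivated aryl fluoride may resist displacement, so that base-induced degradation of the dialkoxide overtakes ring closure. The fallback sets out from ketone 28 and comes back at 31, closing the ring at the ketone oxidation level where the ortho carbonyl activates the fluoride. K2CO3 in DMF at rt should give (2R,3S)-3,7-bis(benzyloxy)-2-[4-(benzyloxy)phenyl]chroman-4-one F7 by carbonyl-activated SNAr, with short reaction time to limit epimerisation at C3 and retro-aldol cleavage. NaBH4 in MeOH/THF at 0 °C should then give 31.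

**Further compounds**

F1 | step 8 | (1R,2R)-2-(benzyloxy)-1-[3,4-bis(benzyloxy)phenyl]-3-[(tert-butyldimethylsilyl)oxy]propan-1-ol | CC(C)(C)[Si](C)(C)OC[C@@H](OCc1ccccc1)[C@H](O)c1ccc(OCc2ccccc2)c(OCc2ccccc2)c1
F2 | step 8 | {[(2R,3R)-2-(benzyloxy)-3-[3,4-bis(benzyloxy)phenyl]-3-[3,5-bis(benzyloxy)phenoxy]propyl]oxy}(tert-butyl)dimethylsilane | CC(C)(C)[Si](C)(C)OC[C@@H](OCc1ccccc1)[C@H](Oc1cc(OCc2ccccc2)cc(OCc2ccccc2)c1)c1ccc(OCc2ccccc2)c(OCc2ccccc2)c1
F3 | step 8 | (2R,3R)-2-(benzyloxy)-3-[3,4-bis(benzyloxy)phenyl]-3-[3,5-bis(benzyloxy)phenoxy]propan-1-ol | OC[C@@H](OCc1ccccc1)[C@H](Oc1cc(OCc2ccccc2)cc(OCc2ccccc2)c1)c1ccc(OCc2ccccc2)c(OCc2ccccc2)c1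
F4 | step 8 | (2S,3R)-2-(benzyloxy)-3-[3,4-bis(benzyloxy)phenyl]-3-[3,5-bis(benzyloxy)phenoxy]propanal | O=C[C@@H](OCc1ccccc1)[C@H](Oc1cc(OCc2ccccc2)cc(OCc2ccccc2)c1)c1ccc(OCc2ccccc2)c(OCc2ccccc2)c1
F5 | step 8 | (2R,3R)-3,5,7-tris(benzyloxy)-2-[3,4-bis(benzyloxy)phenyl]chroman-4-ol (both C4 epimers) | c1c(OCc3ccccc3)cc(OCc3ccccc3)c2c1O[C@H](c1ccc(OCc3ccccc3)c(OCc3ccccc3)c1)[C@H](OCc1ccccc1)C2O
F6 | step 14 | (2R,3S,4S)-3,7-bis(benzyloxy)-2-[4-(benzyloxy)phenyl]-4-(benzylsulfanyl)chromane | c1ccccc1COc1ccc([C@H]2Oc3cc(OCc4ccccc4)ccc3[C@H](SCc3ccccc3)[C@H]2OCc2ccccc2)cc1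
F7 | step 13 | (2R,3S)-3,7-bis(benzyloxy)-2-[4-(benzyloxy)phenyl]chroman-4-one | c1ccccc1COc1ccc([C@H]2Oc3cc(OCc4ccccc4)ccc3C(=O)[C@H]2OCc2ccccc2)cc1
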